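The constants used here are assumed.

Read a finished flask of this kind backwards: each unit of first nucleophile that has left stands as target, so the fraction left at late times gives the yield.

all flasks: substrate 0.014 M; first nucleophile 9.80 mM; protic impurity 0.0140 M; solid second nucleophile 0.0280 M; time 1.0 min

|  | temperature | remark |
|---|---|---|
| ash | 40 °C |  |
| alder | 15 °C |  |
| birch |  | at 65 °C until 30 s, from then on at 15 °C |
| elm | 65 °C |  |

    substrate → intermediate (k1 = 0.140 /s, Ea1 = 79.0 kJ/mol)
    first nucleophile + intermediate → target (k2 = 109 /M/s, Ea2 = 44.0 kJ/mol)
    second nucleophile + intermediate → other capture product (k3 = 69.2 /M/s, Ea3 = 37.0 kJ/mol)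
    intermediate → solvolysis product (k4 = 2.19 /s, Ea4 = 76.0 kJ/mol)
    second nucleophile + protic impurity → quenched reagent (k5 = 0.561 /M/s, Ea5 = 61.0 kJ/mol)
    second nucleophile ⇌ dormant form (K6 = 22.5, k6 = 0.0701 /s, Ea6 = 93.0 kJ/mol, ΔH6 = −11.0 kJ/mol)
    solid second nucleophile ⇌ second nucleophile, rate k7*(cs7 - [second nucleophile]) while solid is left; crystals form when [second nucleophile] > cs7 (cs7 = 1.1 mM, k7 = 0.0375 /s)
    (constants at 40 °C)

- solid second nucleophile is a solid; its amount is given per volume of the solution
- at 40 °C the constants are as listed, elsewhere as the activation energies and enthalpies make them
- at the start none of the solid second nucleophile is in solution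

1. which flask leads in amount of target, in percent of the substrate charged ("all alike" within 1.5 percentage points) (ash / alder / birch / elm / all alike)
2. how much target is there at the end, in percent of the substrate charged: ash
3. how much target is there at the end, in percent of the substrate charged: alder
4. how much target is there at the end, in percent of the substrate charged: birch
5. how much target is there at the end, in percent of the substrate charged: elm

Take the charge of first nucleophile as the unit and call f the fraction of it left. In ash the lifetime of the intermediate by solvolysis is 0.457 s, shorter than the substrate half-life of 4.95 s, so treat it at quasi-steady state. Leave second nucleophile aside for now. Each intermediate then goes to target with the share f/(f+b), where b is the break-even fraction, the fraction of first nucleophile at which capture and solvolysis run equally fast, k4/(k2·cB). In ash b is 2.05. Integrating gives the balance (1−f) + b·ln(1/f) = x, with x the substrate converted, in the same unit.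

In ash 12.1 half-lives pass, so x is the charge ratio 1.43. Solve for the fraction left by rounds. Hold the share at its opening value and get 53.2%. Put each f back into the balance: 62.6%, 59.8%, 60.6%, 60.4%. Target in ash is the used fraction over the charge ratio, 27.7%.

At 65 °C b grows to 5.09, and the same rounds leave 79.1%, then 78.7%, so elm holds 14.9%. The substrate half-life there is 0.525 s, far shorter than the 30 s before cooling, so birch copies elm.

At 15 °C b falls to 0.706, but alder converts 45.3% of its substrate, so x is 0.648. Here the rounds swing, so average neighbours: 62.0%, 68.4%, mean 65.2%, then 65.4%, which is 24.2% target.

Now reforge the weak link, the neglected second nucleophile. Set its capture against solvolysis at the solubility, an upper figure: k3·cs7/k4 is 0.0348 in ash at 40 °C and 0.127 in alder, more than in ash. Leave ash as it stands and raise alder's b to 0.796. The rounds give 68.5%, mean 66.9%, then 67.2%, so alder holds 23.0%. Commit to ash leading.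

The forecast, working with “the intermediate in quasi-steady state”, says ash leads, with ash 27.6%, alder 23%, birch 14.9% and elm 14.9%; its ash figure lies 0.10 percentage points under mine.

The simulation puts ash in the lead: ash 27.6%, alder 22.9%, birch 14.9%, elm 14.9%.

Ash has come to rest for target: at ten times the time it reads 27.6%, and first nucleophile stands at 60.5%, beside the 60.4% of the balance. Its solid second nucleophile still moves, from 93.6% to 52.2%. Alder has not come to rest: substrate falls from 54.7% to 0.238%, and target climbs from 22.9% to 44.8%. Its first nucleophile reaches 36.1%, and that fraction with the raised break-even returns 1.45 in the balance, against a charge ratio of 1.43.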